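Do we stop the flask early or let it run its full 15 d?

| flask | substrate | remark | time |
|---|---|---|---|
| beta | 0.025 M | run made earlier |  |
| zeta | 0.10 M | run made earlier |  |
| flask | 0.050 M |  | 15 d |

| run | time / d | product / % | substrate / % |
|---|---|---|---|
| beta | 4.00 | 0 | 99 |
| beta | 5.00 | 3 | 98 |
| beta | 8.00 | 6 | 97 |
| beta | 10.0 | 13 | 87 |
| beta | 15.0 | 42 | 59 |
| zeta | 4.00 | 23 | 73 |
| zeta | 5.00 | 35 | 61 |
| zeta | 8.00 | 55 | 44 |
| zeta | 10.0 | 62 | 37 |
| zeta | 15.0 | 79 | 25 |

(scatter of a reading: 1.5 percentage points)

1. the moment within 15 d at which there is most product
2. the amount of product, in percent of the substrate charged, at that time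

- a reading or a percentage of product counts all its forms, free or not

Product is still climbing at the last reading of both earlier runs, from 13% to 42% in beta and from 62% to 79% in zeta, so we let the flask run and expect its most product at the end.

For the amount, we replace the curve of final product against charge by its mean slope. Beta and zeta lie 2.00 doublings of the charge apart, so each doubling adds on average 19 percentage points of product at 15.0 d: this is the gain per doubling. The flask lies one doubling above beta, so we commit to 60.5%.

The forecast stands a little lower than ours, at 60% and 15 d, reasoning that “The product should therefore still be rising at 15 d”.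

The flask gives its most product at 15.0 d, namely 60.9%, which is 0.40 points above our reckoning. At that time crystals hold 52.9% of the substrate charged, and they are counted in that product. The steps, the last of them autocatalysis, are these:

    crystals ⇌ product, rate k1*(cs1 - [product]) while solid is left; crystals form when [product] > cs1 (solubility = 3.70 mM, k = 0.00410 /min)
    substrate → product (k = 3.80 × 10⁻⁶ /min)
    substrate + 2 product → 3 product (k = 3.30 /M²/min)

Take the neighbour flask charged with 0.085 M of substrate, read at the same 15.0 d. It lies 1.77 doublings above beta, so the gain per doubling gives 74.7% of product, and that neighbour flask holds 72.2% of product, which is 2.5 points less.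

The runs were computed on assumed constants, noise included.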